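common to all: second end groups 0.900 equiv
- Tuesday's: first end groups 1.0 mM (fed, over 40.0 s); time 50 s; all but first end groups at the start; first end groups goes in evenly over 40.0 s, the run ends at 50 s
- Monday's: first end groups 1.0 mM; one stirred flow tank at steady state, fed with the mixture as stated, mean residence time 150 s
- Friday's: first end groups 1.0 mM; time 50 s; a closed flask charged with all of it at once and left for 50 s
- Thursday's: first end groups 1.0 mM; a single well-mixed tank run continuously and read at steady state, 50 s in it on average

    first end groups + second end groups → links (k1 = 3500 /M/s)
    first end groups + second end groups → rings, rate k2*[first end groups] as long as [second end groups] is above zero (k2 = 5.1 /s)
    second end groups + links ⇌ idle adduct, settled at all times (K3 = 1800 /M)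
    first end groups + links → side product (k4 = 290 /M/s)
    second end groups → decomposed reagent (k5 = 0.082 /s)

- a species is counted by the first end groups in it: one side product counts as two
- amounts and yields of links count idle adduct too
- the stated concentrations are those of everything mixed, before any reaction; amounts are the same in each set-up
- the feed brings no volume worth counting
- run time (Tuesday's): 50 s

* the set-up with the highest amount of links at the outlet or at the end, in percent of the first end groups put in ("none" if the first two lie within 2 percentage points) (Tuesday's / Monday's / Friday's / Thursday's / none)
* amount of links at the outlet or at the end, in percent of the first end groups put in, Tuesday's
* amount of links at the outlet or at the end, in percent of the first end groups put in, Monday's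
* amount of links at the outlet or at the end, in percent of the first end groups put in, Friday's
* amount of links at the outlet or at the end, in percent of the first end groups put in, Thursday's

If this run is repeated, the thing to watch is how much free second end groups stands in the vessel when a first end group arrives, for a first end group has two ways forward: the link step, whose rate grows with the second end groups, and the ring step, whose rate does not. We follow one first end group and ask for its chances. The two ways are equal at the break-even level, the free second end groups as a fraction of the charge of first end groups, 1.46. The chance of a link is then the level divided by the level plus the break-even level.

In Friday's flask the charge of 0.900 equiv lies below the break-even level, so in the first instants rings lead, with a link chance of 38.2%. Each first end group taken removes one second end group, so the chance falls as the run goes on. The half-life of first end groups by the link step alone, 0.22 s, is far shorter than the 8.5 s of second end groups in decay, so we neglect decay here, and we leave out idle adduct too. Summing the chance over the whole charge gives links made 19.9% and rings 70.1%. Once the level reaches zero in this reckoning, the 10.0% of first end groups left over attacks links one for one, and that leaves us reckoning 11.3% links at 50 s.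

Tuesday's feed, 0.0250 /s of the charge, is far slower than the ring step's 5.1 /s, so first end groups stay low while the level lasts. But decay now competes: with the feed-to-decay ratio 0.305, the level reaches zero once 41.9% has been fed, at 16.8 s. The chances sum to links made 7.46%, and the first end groups fed afterwards reduce that to about 0.195%. In a tank with free second end groups present, the ring step alone converts 99.6% of the first end groups fed in Thursday's and 99.9% in Monday's, more than the second end groups supplied. So we set the level at zero in both tanks, where the link chance is zero.

The forecast names Friday's best, with 8.6% there, 0.25% in Tuesday's, and 0% and 0% in Monday's and Thursday's, since in the tanks “free second end groups sit at essentially zero”. The simulation gives Friday's, with 9.44%, 0.288%, 0% and 0% in the same order. Friday's rings stand at 70.9% against our 70.1%. A side product counts as two first end groups and took one link, so the links made in Friday's, those standing plus those lost to side product, come to 18.3% against our 19.9%.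

Neither flask has come to rest at 50 s in every species. Friday's still holds 1.81% of first end groups, and at 500 s these stand at 0%, links have fallen to 7.63% and side product has risen from 17.8% to 21.4%, while rings remain at 70.9%. Tuesday's links go from 0.288% to 0% over the same stretch, and its first end groups from 50.6% to 50.3%. So in Friday's the reading time still matters.

With 3.60 equiv of second end groups in Tuesday's flask, the level starts above the break-even level, and the same sum gives links made 27.4%. The computed flask holds 17.7% links and 18.7% side product, so the links made, counted as for Friday's, come to 27.0%.

The rate constants come from no measurement; what happens was integrated by code.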